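Late in the delta run, between 2.00 min and 5.00 min, the solid substrate was still falling about as fast as between the two readings before, so that stretch was where I began.

| setting | delta | Friday's | Sunday's | Wednesday's | Tuesday's |
|---|---|---|---|---|---|
| solid substrate | 0.97 M | 1.5 M | 0.80 M | 2.0 M | 3.0 M |
| gas | 200 mM (held) | 200 mM (held) | 200 mM (held) | 200 mM (held) | 200 mM (held) |
| remark | run made earlier |  |  |  |  |
| time |  | 5.0 min | 5.0 min | 5.0 min | 5.0 min |

- delta (time / min: target / %, solid substrate / %): 0.417: 2.1, 91.8; 1.00: 10.4, 81.6; 2.00: 22.9, 64.2; 5.00: 56.2, 10.4

(each reading ± 0.3 percentage points)

- as a solid, counted per litre of solution: solid substrate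
- at the start none of the solid substrate is in solution
- at the start none of the gas is in solution
- what has only dissolved of solid substrate counts as not reacted

1. the flasks by amount of target, in percent of the solid substrate charged, highest first, at 5.0 min (Friday's / Sunday's / Wednesday's / Tuesday's)
2. the amount of target, in percent of the solid substrate charged of the flask you put first, at 5.0 min
3. the amount of target, in percent of the solid substrate charged of the flask you put last, at 5.0 min

Over that stretch the solid substrate fell by 0.174 M min⁻¹, with no slowing as the heap shrank. My bench rule was therefore to count in molarity, not percent. As the zero of the scale I took the case in which each flask with solid still present, at the same gas and the same time, makes the same target per litre, whatever its charge. The quantity to carry is the make s, the target gained per litre per minute late in the run, 0.108 M min⁻¹. Delta held 0.545 M of target at its last reading, so I reckoned 18.2% for Tuesday's, 27.3% for Wednesday's and 36.3% for Friday's.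

The border is the solid used in delta by that time, 0.869 M. Friday's charge is 1.73 of that use, but Sunday's is 0.920 of it. So I took the solid substrate in Sunday's flask to be the limiting reagent, and the rule's 68.1% to lie beyond its border.

The forecast gave Sunday's > Friday's > Wednesday's > Tuesday's, with 66% (61% to 70%) for Sunday's, below my unguarded figure, and 18.2% (17.2% to 19.2%) for Tuesday's. Its ground was: “Flasks with excess solid should all reach about 0.545 M”.

The flasks gave Sunday's > Friday's > Wednesday's > Tuesday's, with 65.2% first and 18.3% last.

    solid substrate ⇌ dissolved substrate, rate k1*(cs1 - [dissolved substrate]) while solid is left; crystals form when [dissolved substrate] > cs1 (solubility = 2.20 M, k = 0.00136 s⁻¹)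
    dissolved substrate + partner → target (k = 0.573 M⁻¹ s⁻¹)
    gas ⇌ partner, rate k3*(csat - [partner]) (kL = 0.0256 s⁻¹)
    target ⇌ isomer of the product (K = 0.650, k = 0.00816 s⁻¹)
    partner → decomposition product (k = 5.39 × 10⁻⁶ s⁻¹)

Tuesday's target rose from 9.37% at 2.50 min to 18.3% at 5.0 min, which on its charge is 0.107 M min⁻¹, close to s. The thing to watch is the isomer of the product, at 33.0% in Sunday's at 5.00 min: target there stood at 65.2% against 98.2% in the run without the passing of target into the isomer, the main reason for Sunday's shortfall from the whole charge. For a reading of Tuesday's flask at 3.0 min, s carried on from delta's 2.00 min reading gave me 11.0%; the computed value was 11.2%.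

Readings and results were computed on assumed constants, noise included.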